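The route rests on a [3+3] union of ring A with a C2–C3–C4 unit that creates ring C. Ring A offers O1 and the neighbouring carbon C4a as a 1,3-dinucleophile; C4 (acyl) and C2 (benzylic to the para-oxygenated ring B) form a 1,3-dielectrophile, which is carried as an enantiopure trans-epoxy amide so that C3 already bears its oxygen. In one flask, an ortho-lithiated phenoxide acylates at C4a and the freed phenol then opens the epoxide at C2, giving the trans-(2R,3R) dihydroflavonol. The precursor phenol carries the (R)-diarylethane side chain and two methoxy groups, which make both ortho positions equivalent; the peri methoxy group is cleaved last.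

Key step: step 8

Assumption: the (S)-ligands named in steps 3 and 7 are taken to give the configurations drawn (step 7 by analogy with lanthanoid–BINOL epoxidations of enones, step 3 to be confirmed on the substrate); the mirror-image ligand is used if the sense proves opposite.

Step 1
Reactants: 1 3,5-dimethoxyphenol
Product: 2 (3,5-dimethoxyphenoxy)tri(propan-2-yl)silane
Conditions: TIPSCl, imidazole, DMF, rt
Reagents that add atoms: chlorotri(propan-2-yl)silane, CC(C)[Si](Cl)(C(C)C)C(C)C
Why: O-silylation of the phenol; the bulky silyl ether masks the future O1 and does not direct lithiation to its own ortho positions.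

Step 2
Reactants: 2 (3,5-dimethoxyphenoxy)tri(propan-2-yl)silane; 3 1-[4-(benzyloxy)phenyl]ethan-1-one
Product: 6 {4-[1-(4-(benzyloxy)phenyl)ethenyl]-3,5-dimethoxyphenoxy}tri(propan-2-yl)silane, via aryllithium 4 (not isolated), via tertiary carbinol 5 (not isolated)
Conditions: n-BuLi, THF, 0 °C to rt; LaCl3·2LiCl, then 3, −78 °C to rt; aq. NH4Cl; crude 5: TsOH·H2O (cat.), PhMe, rt
Reagents that add atoms: none
Why: Directed ortho-metalation should occur between the two methoxy groups, 1,2-addition to the ketone is assisted by LaCl3·2LiCl to suppress enolisation, and the doubly activated tertiary benzylic alcohol should undergo acid-catalysed E1 dehydration to the 1,1-diarylethene.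

Step 3
Reactants: 6 {4-[1-(4-(benzyloxy)phenyl)ethenyl]-3,5-dimethoxyphenoxy}tri(propan-2-yl)silane
Product: 7 {4-[(1R)-1-(4-(benzyloxy)phenyl)ethyl]-3,5-dimethoxyphenoxy}tri(propan-2-yl)silane
Conditions: H2 (1–5 bar), [Ir(cod)((S)-t-Bu-PHOX)][B(3,5-(CF3)2C6H3)4] (2 mol %), CH2Cl2, rt
Reagents that add atoms: none
Why: Iridium N,P-ligand-catalysed asymmetric hydrogenation of a 1,1-diarylethene, in which the twisted 2,6-dimethoxyaryl group and the flat 4-benzyloxyphenyl group are sterically well differentiated so that the catalyst should select one alkene face and set the (R)-methine, while the benzyl ether is inert to the homogeneous catalyst.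

Step 4
Reactants: 7 {4-[(1R)-1-(4-(benzyloxy)phenyl)ethyl]-3,5-dimethoxyphenoxy}tri(propan-2-yl)silane
Product: 8 4-[(1R)-1-(4-(benzyloxy)phenyl)ethyl]-3,5-dimethoxyphenol
Conditions: Bu4NF, THF, 0 °C; aq. NH4Cl
Reagents that add atoms: none
Why: Fluoride-mediated desilylation of the aryl silyl ether should free the phenol without touching the benzyl ether or the methine.

Step 5
Reactants: 8 4-[(1R)-1-(4-(benzyloxy)phenyl)ethyl]-3,5-dimethoxyphenol
Product: 9 2-bromo-4-[(1R)-1-(4-(benzyloxy)phenyl)ethyl]-3,5-dimethoxyphenol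
Conditions: NBS (1.0 equiv), CH2Cl2, −78 to −20 °C, dark
Reagents that add atoms: N-bromosuccinimide, O=C1CCC(=O)N1Br
Why: Electrophilic aromatic bromination should go ortho to the free hydroxyl on the trioxygenated ring, far more reactive than the benzyloxyphenyl ring, and the two ortho positions are equivalent so only one monobromide can form.

Step 6
Reactants: 10 (2E)-3-[4-(benzyloxy)phenyl]prop-2-enoic acid
Product: 11 (2E)-3-[4-(benzyloxy)phenyl]-1-(morpholin-4-yl)prop-2-en-1-one
Conditions: morpholine, EDC·HCl, HOBt (cat.), Et3N, CH2Cl2, 0 °C to rt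
Reagents that add atoms: morpholine, C1COCCN1
Why: Carbodiimide amide coupling should give the morpholine amide, which serves both as a substrate for catalytic asymmetric epoxidation and as a Weinreb-type acyl donor.

Step 7
Reactants: 11 (2E)-3-[4-(benzyloxy)phenyl]-1-(morpholin-4-yl)prop-2-en-1-one
Product: 12 [(2R,3S)-3-(4-(benzyloxy)phenyl)oxiran-2-yl](morpholin-4-yl)methanone
Conditions: Sm(O-i-Pr)3 (10 mol %), (S)-BINOL (10 mol %), Ph3As=O (10 mol %), t-BuOOH, 4 Å MS, THF, rt
Reagents that add atoms: tert-butyl hydroperoxide, CC(C)(C)OO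
Why: Lanthanoid–BINOL-catalysed nucleophilic (Weitz–Scheffer type) epoxidation of an α,β-unsaturated amide, in which the chiral samarium peroxide should add to one face of the E-alkene and give the trans-(2R,3S) epoxide, setting the future C3.

Step 8
Reactants: 9 2-bromo-4-[(1R)-1-(4-(benzyloxy)phenyl)ethyl]-3,5-dimethoxyphenol; 12 [(2R,3S)-3-(4-(benzyloxy)phenyl)oxiran-2-yl](morpholin-4-yl)methanone
Product: 16 (2R,3R)-2-[4-(benzyloxy)phenyl]-6-[(1R)-1-(4-(benzyloxy)phenyl)ethyl]-3-hydroxy-5,7-dimethoxy-2,3-dihydro-4H-chromen-4-one, via dilithio phenoxide 13 (not isolated), via lithium hemiaminal adduct 14 (not isolated), via epoxy ketone 15 (not isolated)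
Conditions: n-BuLi (2.05 equiv), THF, −78 °C; 12, −78 to −30 °C; then 2 M aq. HCl, 0 °C to rt
Reagents that add atoms: none
Why: Phenol deprotonation and bromine–lithium exchange turn 9 into the O,C-dianion 13, whose aryl carbon adds to the morpholine amide of 12 (Weinreb-type ketone synthesis, C4–C4a) to give the chelated adduct 14; acidification releases the 2'-hydroxychalcone epoxide 15, whose phenol oxygen should attack the benzylic epoxide carbon at once (O1–C2). The closest known reactions are the addition of organolithiums to α,β-epoxy morpholine amides and the acid-mediated cyclisation of 2'-hydroxychalcone epoxides to dihydroflavonols, here run in one flask. Ring C closes by a 6-endo-tet epoxide opening, favoured over the 5-exo mode under acid because positive charge develops at C2, benzylic to the para-alkoxyphenyl ring B. C3 keeps the configuration of the epoxide α-carbon, whose C–O bond is untouched, and C2 forms with inversion at the β-carbon, so the trans-(2R,3S) epoxide gives the trans-(2R,3R) product; any leakage through a benzylic cation should be corrected because the 2,3-trans diequatorial isomer is also the thermodynamic one, reached by reversible opening of the O1–C2 bond. The step needs acylation at C4a and closure through O1: the bromine fixes the carbon, the adjacent hydroxyl is the only free one, and the two methoxy groups made the choice of ortho position in step 5 degenerate. Attack at the amide in preference to the epoxide is secured by the low temperature and the chelating morpholine amide.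

Step 9
Reactants: 16 (2R,3R)-2-[4-(benzyloxy)phenyl]-6-[(1R)-1-(4-(benzyloxy)phenyl)ethyl]-3-hydroxy-5,7-dimethoxy-2,3-dihydro-4H-chromen-4-one
Product: 17 (2R,3R)-3,5-dihydroxy-2-(4-hydroxyphenyl)-6-[(1R)-1-(4-hydroxyphenyl)ethyl]-7-methoxy-2,3-dihydro-4H-chromen-4-one
Conditions: BCl3 (excess), C6HMe5, CH2Cl2, −78 °C to rt; then MeOH/H2O
Reagents that add atoms: none
Why: Lewis-acid ether cleavage in which BCl3 with pentamethylbenzene as cation scavenger should remove both aryl benzyl ethers, and the 5-methoxy group alone should be demethylated through the six-membered boron chelate with the C4 carbonyl, leaving the unchelated 7-methoxy group.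

Compound list
1 | 3,5-dimethoxyphenol | COc1cc(O)cc(OC)c1 | starting material
2 | (3,5-dimethoxyphenoxy)tri(propan-2-yl)silane | COc1cc(O[Si](C(C)C)(C(C)C)C(C)C)cc(OC)c1 | intermediate
3 | 1-[4-(benzyloxy)phenyl]ethan-1-one | CC(=O)c1ccc(OCc2ccccc2)cc1 | starting material
4 | [2,6-dimethoxy-4-(tri(propan-2-yl)silyloxy)phenyl]lithium | COc1cc(O[Si](C(C)C)(C(C)C)C(C)C)cc(OC)c1[Li] | intermediate
5 | 1-[4-(benzyloxy)phenyl]-1-[2,6-dimethoxy-4-(tri(propan-2-yl)silyloxy)phenyl]ethan-1-ol (racemic) | COc1cc(O[Si](C(C)C)(C(C)C)C(C)C)cc(OC)c1C(C)(O)c1ccc(OCc2ccccc2)cc1 | intermediate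
6 | {4-[1-(4-(benzyloxy)phenyl)ethenyl]-3,5-dimethoxyphenoxy}tri(propan-2-yl)silane | COc1cc(O[Si](C(C)C)(C(C)C)C(C)C)cc(OC)c1C(=C)c1ccc(OCc2ccccc2)cc1 | intermediate
7 | {4-[(1R)-1-(4-(benzyloxy)phenyl)ethyl]-3,5-dimethoxyphenoxy}tri(propan-2-yl)silane | COc1cc(O[Si](C(C)C)(C(C)C)C(C)C)cc(OC)c1[C@H](C)c1ccc(OCc2ccccc2)cc1 | intermediate
8 | 4-[(1R)-1-(4-(benzyloxy)phenyl)ethyl]-3,5-dimethoxyphenol | COc1cc(O)cc(OC)c1[C@H](C)c1ccc(OCc2ccccc2)cc1 | intermediate
9 | 2-bromo-4-[(1R)-1-(4-(benzyloxy)phenyl)ethyl]-3,5-dimethoxyphenol | COc1cc(O)c(Br)c(OC)c1[C@H](C)c1ccc(OCc2ccccc2)cc1 | intermediate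
10 | (2E)-3-[4-(benzyloxy)phenyl]prop-2-enoic acid | OC(=O)/C=C/c1ccc(OCc2ccccc2)cc1 | starting material
11 | (2E)-3-[4-(benzyloxy)phenyl]-1-(morpholin-4-yl)prop-2-en-1-one | O=C(/C=C/c1ccc(OCc2ccccc2)cc1)N1CCOCC1 | intermediate
12 | [(2R,3S)-3-(4-(benzyloxy)phenyl)oxiran-2-yl](morpholin-4-yl)methanone | O=C([C@@H]1O[C@H]1c1ccc(OCc2ccccc2)cc1)N1CCOCC1 | intermediate
13 | lithium 4-[(1R)-1-(4-(benzyloxy)phenyl)ethyl]-2-lithio-3,5-dimethoxyphenolate | COc1cc(O[Li])c([Li])c(OC)c1[C@H](C)c1ccc(OCc2ccccc2)cc1 | intermediate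
14 | dilithium salt of the morpholine hemiaminal from 13 and 12, epoxide (2R,3S), hemiaminal carbon undefined | COc1cc(O[Li])c(C(O[Li])(N2CCOCC2)[C@@H]2O[C@H]2c2ccc(OCc3ccccc3)cc2)c(OC)c1[C@H](C)c1ccc(OCc2ccccc2)cc1 | intermediate
15 | [(2R,3S)-3-(4-(benzyloxy)phenyl)oxiran-2-yl]{3-[(1R)-1-(4-(benzyloxy)phenyl)ethyl]-6-hydroxy-2,4-dimethoxyphenyl}methanone | COc1cc(O)c(C(=O)[C@@H]2O[C@H]2c2ccc(OCc3ccccc3)cc2)c(OC)c1[C@H](C)c1ccc(OCc2ccccc2)cc1 | intermediate
16 | (2R,3R)-2-[4-(benzyloxy)phenyl]-6-[(1R)-1-(4-(benzyloxy)phenyl)ethyl]-3-hydroxy-5,7-dimethoxy-2,3-dihydro-4H-chromen-4-one | COc1cc2c(c(OC)c1[C@H](C)c1ccc(OCc3ccccc3)cc1)C(=O)[C@H](O)[C@@H](c1ccc(OCc3ccccc3)cc1)O2 | intermediate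
17 | (2R,3R)-3,5-dihydroxy-2-(4-hydroxyphenyl)-6-[(1R)-1-(4-hydroxyphenyl)ethyl]-7-methoxy-2,3-dihydro-4H-chromen-4-one | COc1cc2c(c(O)c1[C@H](C)c1ccc(O)cc1)C(=O)[C@H](O)[C@@H](c1ccc(O)cc1)O2 | target

Total step count: 9. Longest linear sequence: 7 (steps 1, 2, 3, 4, 5, 8, 9).

Steps most likely to fail

Step 8 (key step). The aggregated dianion may add slowly or attack the epoxide instead of the amide, and on acidification acyl migration or 5-exo closure may compete with the 6-endo opening. Fallback: from 9, the phenol is protected (MOMCl, i-Pr2NEt, CH2Cl2) as the methoxymethyl ether F1. Bromine–lithium exchange (n-BuLi, THF, −78 °C) and addition to 12 give the 2'-O-methoxymethyl epoxy ketone F2, which is isolated. HCl in MeOH at 45 °C then removes the acetal and cyclises the freed phenol onto the epoxide, returning to the route at 16.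

Step 3. Facial selectivity in the hydrogenation may be poor, or turnover slow at the hindered alkene. Fallback: from 6, hydrogenation without asymmetric induction (H2, [Ir(cod)(PCy3)(py)]PF6, CH2Cl2) gives the racemic silyl ether F3. Bu4NF gives the racemic phenol F4, and preparative chromatography on a chiral stationary phase delivers the (R)-enantiomer, returning at 8.

Step 9. Benzyl cations may transfer to the electron-rich C8 of ring A, the Lewis acid may open the O1–C2 bond with erosion of the 2,3-trans configuration, or cleavage of the chelated methyl ether may stay incomplete. Fallback: from 16, hydrogenolysis (H2, 10% Pd/C, EtOAc/MeOH) removes both benzyl groups to give the dimethyl ether F5. Chelation-controlled demethylation with MgI2 in THF at 50 °C then cleaves only the 5-methoxy group, returning at 17.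

Further compounds
F1 | step 8 | 4-[(1R)-1-(4-(benzyloxy)phenyl)ethyl]-2-bromo-3,5-dimethoxy-1-(methoxymethoxy)benzene | COc1cc(OCOC)c(Br)c(OC)c1[C@H](C)c1ccc(OCc2ccccc2)cc1
F2 | step 8 | [(2R,3S)-3-(4-(benzyloxy)phenyl)oxiran-2-yl]{3-[(1R)-1-(4-(benzyloxy)phenyl)ethyl]-2,4-dimethoxy-6-(methoxymethoxy)phenyl}methanone | COc1cc(OCOC)c(C(=O)[C@@H]2O[C@H]2c2ccc(OCc3ccccc3)cc2)c(OC)c1[C@H](C)c1ccc(OCc2ccccc2)cc1
F3 | step 3 | racemic {4-[1-(4-(benzyloxy)phenyl)ethyl]-3,5-dimethoxyphenoxy}tri(propan-2-yl)silane | COc1cc(O[Si](C(C)C)(C(C)C)C(C)C)cc(OC)c1C(C)c1ccc(OCc2ccccc2)cc1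
F4 | step 3 | racemic 4-[1-(4-(benzyloxy)phenyl)ethyl]-3,5-dimethoxyphenol | COc1cc(O)cc(OC)c1C(C)c1ccc(OCc2ccccc2)cc1
F5 | step 9 | (2R,3R)-3-hydroxy-2-(4-hydroxyphenyl)-6-[(1R)-1-(4-hydroxyphenyl)ethyl]-5,7-dimethoxy-2,3-dihydro-4H-chromen-4-one | COc1cc2c(c(OC)c1[C@H](C)c1ccc(O)cc1)C(=O)[C@H](O)[C@@H](c1ccc(O)cc1)O2
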